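**Retrosynthetic overview**
1. Target ⇐ one acid-triggered cascade on a 5-12-5 tricyclic tertiary allylic alcohol: C10–C11–C12 allyl cation, transannular C2–C12 bond (rings C and B close together), 1,2-hydride shifts H2→C3 and H12→C2, water capture at C12.
2. Twelve-membered ring ⇐ B-alkyl Suzuki ring closure at C3–C4, after a B-alkyl Suzuki union of the two halves at C12–C13 (sets C14).
3. Ring D half ⇐ (S)-limonene: ozonolysis/aldol ring contraction, Johnson–Claisen rearrangement (C15 quaternary centre), alkyne to (E)-vinyl bromide.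
4. Ring A half ⇐ (R)-pulegone: Favorskii ring contraction, ozonolysis, ethynylation, methylalumination–iodination.
5. Ring order: D and A from the chiral pool → macrocycle → C and B in the last step.

Assumption: atoms carry the geranylfarnesyl diphosphate numbering (C1 = CH2 between C2 and C15; C12 = carbinol carbon of the target), and (S)-(−)-limonene and (R)-(+)-pulegone are taken as cheap commercial terpenes.

**Route**

Step 1
Reactants: 1 (S)-(−)-limonene
Product: 2 (S)-p-menth-1-ene
Conditions: H2 (1 atm), RhCl(PPh3)3 (1 mol%), benzene–EtOH, rt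
Reagents that add atoms: none
Why: Chemoselective homogeneous hydrogenation reduces the unhindered 1,1-disubstituted isopropenyl group far faster than the trisubstituted ring alkene, and the C4 stereocentre (later C18) is untouched.

Step 2
Reactants: 2 (S)-p-menth-1-ene
Product: 4 (5R)-2-methyl-5-(propan-2-yl)cyclopent-1-ene-1-carbaldehyde, via keto aldehyde 3 (not isolated)
Conditions: O3, CH2Cl2, −78 °C; Me2S; then piperidine, AcOH, toluene, 80 °C
Reagents that add atoms: ozone, [O-][O+]=O
Why: Ozonolysis followed by enamine-mediated intramolecular aldol condensation (aldehyde α-carbon onto the methyl ketone) gives the cyclopentene carbaldehyde, with the isopropyl stereocentre carried over unchanged.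

Step 3
Reactants: 4 (5R)-2-methyl-5-(propan-2-yl)cyclopent-1-ene-1-carbaldehyde
Product: 5 [(5R)-2-methyl-5-(propan-2-yl)cyclopent-1-en-1-yl]methanol
Conditions: NaBH4, CeCl3·7H2O, MeOH, 0 °C
Reagents that add atoms: none
Why: Luche reduction gives clean 1,2-reduction of the enal to the primary allylic alcohol.

Step 4
Reactants: 5 [(5R)-2-methyl-5-(propan-2-yl)cyclopent-1-en-1-yl]methanol
Product: 7 ethyl 2-[(1R,3R)-1-methyl-2-methylidene-3-(propan-2-yl)cyclopentyl]acetate, via ketene acetal 6 (not isolated)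
Conditions: MeC(OEt)3, EtCO2H (cat.), 140 °C, EtOH distilled off
Reagents that add atoms: triethyl orthoacetate, CC(OCC)(OCC)OCC
Why: Johnson–Claisen rearrangement forms the C15 quaternary centre through a chair transition state on the ring face anti to the neighbouring C18 isopropyl group (CH2CO2Et trans to isopropyl, methyl cis) and leaves C13 as an exocyclic methylene.

Step 5
Reactants: 7 ethyl 2-[(1R,3R)-1-methyl-2-methylidene-3-(propan-2-yl)cyclopentyl]acetate
Product: 9 (1R,3R)-1-methyl-2-methylidene-3-(propan-2-yl)-1-(prop-2-yn-1-yl)cyclopentane, via aldehyde 8 (not isolated)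
Conditions: i-Bu2AlH, CH2Cl2, −78 °C; then MeOH, K2CO3, MeC(O)C(N2)P(O)(OMe)2, −78 °C → rt
Reagents that add atoms: dimethyl (1-diazo-2-oxopropyl)phosphonate, CC(=O)C(=[N+]=[N-])P(=O)(OC)OC
Why: One-pot partial ester reduction and Seyferth–Gilbert homologation with the Ohira–Bestmann reagent converts C2 into the alkyne carbon and adds C3, with no stereocentre involved.

Step 6
Reactants: 9 (1R,3R)-1-methyl-2-methylidene-3-(propan-2-yl)-1-(prop-2-yn-1-yl)cyclopentane
Product: 10 (1R,3R)-1-(but-2-yn-1-yl)-1-methyl-2-methylidene-3-(propan-2-yl)cyclopentane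
Conditions: n-BuLi, THF, −78 °C; MeI, −78 °C → rt
Reagents that add atoms: iodomethane, CI
Why: Acetylide alkylation installs the C3 methyl group.

Step 7
Reactants: 10 (1R,3R)-1-(but-2-yn-1-yl)-1-methyl-2-methylidene-3-(propan-2-yl)cyclopentane
Product: 12 (1R,3R)-1-[(2E)-3-bromobut-2-en-1-yl]-1-methyl-2-methylidene-3-(propan-2-yl)cyclopentane, via alkenylzirconocene 11 (not isolated)
Conditions: Cp2Zr(H)Cl (1.6 equiv), THF, rt → 40 °C; NBS, 0 °C
Reagents that add atoms: N-bromosuccinimide, O=C1CCC(=O)N1Br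
Why: Syn hydrozirconation, equilibrated with excess reagent so that zirconium sits on the less hindered methyl-bearing alkyne carbon (the other side is neopentyl-like), then bromodezirconation with retention fixes the E-trisubstituted C2=C3 geometry; the hindered exocyclic methylene reacts more slowly.

Step 8
Reactants: 13 (R)-(+)-pulegone
Product: 15 methyl (1S,5R)-5-methyl-2-(propan-2-ylidene)cyclopentane-1-carboxylate, via pulegone dibromide 14 (not isolated)
Conditions: Br2, Et2O, −10 °C; then NaOMe, MeOH, reflux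
Reagents that add atoms: sodium methoxide, [Na+].[O-]C
Why: Bromination and Favorskii ring contraction give the pulegenate, and methoxide equilibrates the epimerizable α-centre to the trans ester (C5 trans to the C7 methyl, which comes unchanged from pulegone).

Step 9
Reactants: 15 methyl (1S,5R)-5-methyl-2-(propan-2-ylidene)cyclopentane-1-carboxylate
Product: 17 (1R,2S)-2-ethenyl-1-methyl-3-(propan-2-ylidene)cyclopentane, via aldehyde 16 (not isolated)
Conditions: i-Bu2AlH, toluene, −78 °C; then Ph3PCH3Br/KOt-Bu, THF, −78 °C → rt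
Reagents that add atoms: methyltriphenylphosphonium bromide, C[P+](c1ccccc1)(c1ccccc1)c1ccccc1.[Br-]
Why: One-pot partial reduction and Wittig methylenation keeps the isomerization-prone β,γ-unsaturated aldehyde masked as its aluminium hemiacetal until it is olefinated, and the trans relationship is retained.

Step 10
Reactants: 17 (1R,2S)-2-ethenyl-1-methyl-3-(propan-2-ylidene)cyclopentane
Product: 18 (2S,3R)-2-ethenyl-3-methylcyclopentan-1-one
Conditions: O3 (1.0 equiv, Sudan Red 7B end point), CH2Cl2–pyridine, −78 °C; Me2S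
Reagents that add atoms: ozone, [O-][O+]=O
Why: Chemoselective ozonolysis cleaves the electron-rich tetrasubstituted isopropylidene much faster than the monosubstituted vinyl group and unveils the C10 ketone; the α-centre stays in the favoured trans form.

Step 11
Reactants: 18 (2S,3R)-2-ethenyl-3-methylcyclopentan-1-one
Product: 19 (1R,2S,3R)-2-ethenyl-1-ethynyl-3-methylcyclopentan-1-ol
Conditions: HC≡CMgBr, LaCl3·2LiCl (30 mol%), THF, 0 °C
Reagents that add atoms: ethynylmagnesium bromide, C#C[Mg]Br
Why: Lewis-acid-assisted Grignard 1,2-addition outruns enolization of the α-vinyl ketone; attack anti to the vinyl group gives mainly the epimer shown, and the C10 configuration is irrelevant because this centre is ionized in step 15.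

Step 12
Reactants: 19 (1R,2S,3R)-2-ethenyl-1-ethynyl-3-methylcyclopentan-1-ol
Product: 21 (1R,2S,3R)-2-ethenyl-1-[(1E)-1-iodoprop-1-en-2-yl]-3-methylcyclopentan-1-ol, via alkenylalane 20 (not isolated)
Conditions: Me3Al (3 equiv), Cp2ZrCl2 (30 mol%), CH2Cl2, 0 °C → rt; I2, THF, −30 °C
Reagents that add atoms: trimethylaluminium, C[Al](C)C; iodine, II
Why: Negishi zirconium-catalysed syn methylalumination puts the methyl on the internal carbon (C11) and aluminium on C12, and iodinolysis with retention gives the E-iodide (iodine trans to the carbinol carbon), the geometry that later gives a sickle-shaped rather than U-shaped allyl cation.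

Step 13
Reactants: 12 (1R,3R)-1-[(2E)-3-bromobut-2-en-1-yl]-1-methyl-2-methylidene-3-(propan-2-yl)cyclopentane, 21 (1R,2S,3R)-2-ethenyl-1-[(1E)-1-iodoprop-1-en-2-yl]-3-methylcyclopentan-1-ol
Product: 23 (1R,2S,3R)-1-[(1E)-3-{(1S,2R,5R)-2-[(2E)-3-bromobut-2-en-1-yl]-2-methyl-5-(propan-2-yl)cyclopentyl}prop-1-en-2-yl]-2-ethenyl-3-methylcyclopentan-1-ol, via alkylborane 22 (not isolated)
Conditions: 12, 9-BBN-H (1.1 equiv), THF, 0 → 50 °C, then H2O; then 21, Pd(dppf)Cl2 (10 mol%), AsPh3, Cs2CO3, DMF–H2O, 35 °C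
Reagents that add atoms: none
Why: Hydroboration of the exocyclic methylene from the face opposite the C18 isopropyl group sets C14 (C13 syn to isopropyl and methyl, the contra-thermodynamic all-cis array), and B-alkyl Suzuki–Miyaura coupling forms C12–C13 selectively at the C–I bond; the E-bromide of 22 cannot self-couple and the E-iodide of 21 cannot undergo Heck closure onto its vinyl group, since either would need a trans-cycloalkene in a small ring.

Step 14
Reactants: 23 (seco-macrocycle from step 13)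
Product: 25 (2E,11E)-5-12-5 tricyclic tertiary allylic alcohol, via alkylborane 24 (not isolated)
Conditions: 9-BBN-H (2.5 equiv), THF, rt; then syringe-pump addition to Pd(dppf)Cl2 (15 mol%), AsPh3, Cs2CO3, DMF–THF–H2O, 60 °C, 2 mM
Reagents that add atoms: none
Why: 9-BBN-H hydroborates only the monosubstituted vinyl group, and intramolecular B-alkyl Suzuki–Miyaura coupling of the unhindered primary borane with the E-vinyl bromide closes the twelve-membered ring at C3–C4 with retention of the E-C2=C3 geometry.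

Step 15
Reactants: 25 (2E,11E)-5-12-5 tricyclic tertiary allylic alcohol
Product: 30 target, via macrocyclic allyl cation 26 (not isolated), via tetracyclic C3 cation 27 (not isolated), via C2 cation 28 (not isolated), via C12 allyl cation 29 (not isolated)
Conditions: TfOH (2 mol%), (CF3)2CHOH, H2O (5 equiv), −20 → 0 °C, 1 mM; Et3N quench
Reagents that add atoms: water, O
Why: Proposed new method: ionizing the tertiary allylic alcohol in a cation-stabilizing, weakly nucleophilic solvent gives the same C10–C11–C12 allyl cation 26 that the cyclase reaches, the E-C2=C3 olefin lying across the twelve-membered ring adds to C12 through a six-membered array so that rings C and B close in one bond-forming event (27), the tertiary C3 cation is discharged by two suprafacial, mutually anti 1,2-hydride shifts (H2 to C3 sets C3, then H12 to the β-face of C2 sets C2) through tertiary 28 to the tertiary allylic cation 29, the thermodynamic sink, and water adds to C12 from the axial α-face so that the eight-membered ring ends trans-diequatorial on a chair ring C with C10=C11 exocyclic to the five-membered ring; because allyl cation–olefin addition is reversible, only the folding that can drain through this hydride relay to the strain-free trans-fused framework is consumed (Curtin–Hammett); closest known reaction type: acid-induced transannular cation–olefin cyclizations of macrocyclic terpenes terminated by water (caryophyllene to caryolan-1-ol, humulene to apollan-11-ol) and allylic-alcohol-initiated cation–olefin cyclizations in (CF3)2CHOH.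

**Compound list**

1 | (S)-(−)-limonene, (4S)-1-methyl-4-(prop-1-en-2-yl)cyclohex-1-ene | CC1=CC[C@H](CC1)C(C)=C | starting material
2 | (S)-p-menth-1-ene, (4S)-1-methyl-4-(propan-2-yl)cyclohex-1-ene | CC1=CC[C@H](CC1)C(C)C | intermediate
3 | (3S)-6-oxo-3-(propan-2-yl)heptanal | CC(=O)CC[C@@H](CC=O)C(C)C | intermediate (not isolated)
4 | (5R)-2-methyl-5-(propan-2-yl)cyclopent-1-ene-1-carbaldehyde | CC1=C(C=O)[C@@H](C(C)C)CC1 | intermediate
5 | [(5R)-2-methyl-5-(propan-2-yl)cyclopent-1-en-1-yl]methanol | CC1=C(CO)[C@@H](C(C)C)CC1 | intermediate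
6 | mixed ketene acetal, 1-ethoxy-1-{[(5R)-2-methyl-5-(propan-2-yl)cyclopent-1-en-1-yl]methoxy}ethene | CC1=C(COC(=C)OCC)[C@@H](C(C)C)CC1 | intermediate (not isolated)
7 | ethyl 2-[(1R,3R)-1-methyl-2-methylidene-3-(propan-2-yl)cyclopentyl]acetate (CH2CO2Et trans to isopropyl) | C=C1[C@@H](C(C)C)CC[C@]1(C)CC(=O)OCC | intermediate
8 | 2-[(1R,3R)-1-methyl-2-methylidene-3-(propan-2-yl)cyclopentyl]acetaldehyde | C=C1[C@@H](C(C)C)CC[C@]1(C)CC=O | intermediate (not isolated)
9 | (1R,3R)-1-methyl-2-methylidene-3-(propan-2-yl)-1-(prop-2-yn-1-yl)cyclopentane | C=C1[C@@H](C(C)C)CC[C@]1(C)CC#C | intermediate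
10 | (1R,3R)-1-(but-2-yn-1-yl)-1-methyl-2-methylidene-3-(propan-2-yl)cyclopentane | C=C1[C@@H](C(C)C)CC[C@]1(C)CC#CC | intermediate
11 | (E)-alkenylzirconocene chloride of 10 (Zr on C3, syn to H on C2) | C=C1[C@@H](C(C)C)CC[C@]1(C)C/C=C(\C)[Zr](Cl)(C2C=CC=C2)C2C=CC=C2 | intermediate (not isolated)
12 | (1R,3R)-1-[(2E)-3-bromobut-2-en-1-yl]-1-methyl-2-methylidene-3-(propan-2-yl)cyclopentane | C=C1[C@@H](C(C)C)CC[C@]1(C)C/C=C(\C)Br | intermediate
13 | (R)-(+)-pulegone, (5R)-5-methyl-2-(propan-2-ylidene)cyclohexan-1-one | C[C@@H]1CCC(=C(C)C)C(=O)C1 | starting material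
14 | pulegone dibromide, (5R)-2-bromo-2-(2-bromopropan-2-yl)-5-methylcyclohexan-1-one (C2 epimers) | C[C@@H]1CCC(Br)(C(C)(C)Br)C(=O)C1 | intermediate (not isolated)
15 | methyl (1S,5R)-5-methyl-2-(propan-2-ylidene)cyclopentane-1-carboxylate (methyl trans-pulegenate) | COC(=O)[C@H]1[C@H](C)CCC1=C(C)C | intermediate
16 | (1S,5R)-5-methyl-2-(propan-2-ylidene)cyclopentane-1-carbaldehyde | O=C[C@H]1[C@H](C)CCC1=C(C)C | intermediate (not isolated)
17 | (1R,2S)-2-ethenyl-1-methyl-3-(propan-2-ylidene)cyclopentane (vinyl trans to methyl) | C=C[C@H]1[C@H](C)CCC1=C(C)C | intermediate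
18 | (2S,3R)-2-ethenyl-3-methylcyclopentan-1-one | C=C[C@H]1[C@H](C)CCC1=O | intermediate
19 | (1R,2S,3R)-2-ethenyl-1-ethynyl-3-methylcyclopentan-1-ol (major C1 epimer; the minor one is carried along) | C=C[C@H]1[C@H](C)CC[C@]1(O)C#C | intermediate
20 | (E)-alkenyl(dimethyl)alane dimethylaluminium alkoxide of 19 | C=C[C@H]1[C@H](C)CC[C@]1(O[Al](C)C)/C(C)=C/[Al](C)C | intermediate (not isolated)
21 | (1R,2S,3R)-2-ethenyl-1-[(1E)-1-iodoprop-1-en-2-yl]-3-methylcyclopentan-1-ol | C=C[C@H]1[C@H](C)CC[C@]1(O)/C(C)=C/I | intermediate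
22 | 9-{[(1S,2R,5R)-2-[(2E)-3-bromobut-2-en-1-yl]-2-methyl-5-(propan-2-yl)cyclopentyl]methyl}-9-borabicyclo[3.3.1]nonane | B1(C[C@H]2[C@@H](C(C)C)CC[C@]2(C)C/C=C(\C)Br)C3CCCC1CCC3 | intermediate (not isolated)
23 | (1R,2S,3R)-1-[(1E)-3-{(1S,2R,5R)-2-[(2E)-3-bromobut-2-en-1-yl]-2-methyl-5-(propan-2-yl)cyclopentyl}prop-1-en-2-yl]-2-ethenyl-3-methylcyclopentan-1-ol | C=C[C@H]1[C@H](C)CC[C@]1(O)/C(C)=C/C[C@H]2[C@@H](C(C)C)CC[C@]2(C)C/C=C(\C)Br | intermediate
24 | B-alkyl-9-BBN of 23 (boron on C4) | B1(CC[C@H]2[C@H](C)CC[C@]2(O)/C(C)=C/C[C@H]3[C@@H](C(C)C)CC[C@]3(C)C/C=C(\C)Br)C4CCCC1CCC4 | intermediate (not isolated)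
25 | (2E,11E)-5-12-5 tricyclic alcohol: ring A cyclopentanol (C6–C10, 7-methyl, 10-OH) and ring D cyclopentane (C14–C18, 15-methyl, 18-isopropyl) bridged by C10–C11(Me)=C12H–C13H2–C14 and C15–C1H2–C2H=C3(Me)–C4H2–C5H2–C6 | C/C1=C\C[C@H]2[C@@H](C(C)C)CC[C@]2(C)C/C=C(\C)CC[C@H]3[C@H](C)CC[C@]13O | intermediate
26 | macrocyclic C10–C11–C12 allyl cation | C/C1=C\C[C@H]2[C@@H](C(C)C)CC[C@]2(C)C/C=C(\C)CC[C@H]3[C@H](C)CC[C+]13 | intermediate (not isolated)
27 | tetracyclic C3 cation after C2–C12 bond formation (H2 α, H12 β) | C/C1=C2\CC[C@@H](C)[C@@H]2CC[C+](C)[C@@H]2C[C@@]3(C)CC[C@H](C(C)C)[C@@H]3C[C@@H]12 | intermediate (not isolated)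
28 | tetracyclic C2 cation after H2→C3 shift | C/C1=C2\CC[C@@H](C)[C@@H]2CC[C@H](C)[C+]2C[C@@]3(C)CC[C@H](C(C)C)[C@@H]3C[C@@H]12 | intermediate (not isolated)
29 | tetracyclic C12 allyl cation after H12→C2 shift | C/C1=C2\CC[C@@H](C)[C@@H]2CC[C@H](C)[C@H]2C[C@@]3(C)CC[C@H](C(C)C)[C@@H]3C[C+]12 | intermediate (not isolated)
30 | target | C/C1=C2\CC[C@@H](C)[C@@H]2CC[C@H](C)[C@H]2C[C@@]3(C)CC[C@H](C(C)C)[C@@H]3C[C@]12O | target

**Totals**

Total steps: 15. Longest linear sequence: 10 (steps 1–7, 13, 14, 15); steps 8–12 form the second branch.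

**Steps most likely to fail, with fallbacks**

Step 15 (cascade). The ionization may stop at dienes, trap the C3 cation, or give C2/C3 epimers if the macrocycle folds differently from the enzyme-bound substrate. The fallback sets out from 25 and comes back at 30. Oxidative 1,3-transposition of 25 with [C5H5NH][CrO3Cl] in CH2Cl2 (Babler–Dauben) gives the macrocyclic enone F1, with a C12 ketone and the C10=C11 bond. Me2AlCl at −78 °C then promotes a transannular carbonyl-ene (Prins) addition of C2 to the activated C12 carbonyl. The chair array with C11 and C3 equatorial delivers the C12 α-hydroxyl and the C2 β-hydrogen directly, giving the exocyclic-methylene alcohol F2. Hydroxyl-directed hydrogenation with H2 (1 atm) and [Ir(cod)(PCy3)(py)]PF6, stopped after one equivalent, adds hydrogen to C3 from the face of the C12 hydroxyl and gives 30.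

Step 14 (macrocyclic B-alkyl Suzuki coupling). Protodeboronation or oligomerization may win at high dilution. The fallback sets out from 23 and comes back at 25. Hydroboration–oxidation of the vinyl group (9-BBN-H; NaBO3·4H2O) gives the primary alcohol F3. I2, PPh3 and imidazole at 0 °C convert it into the primary iodide F4. Zinc insertion (Zn, LiCl, THF) gives the alkylzinc iodide F5, which is cyclized onto the vinyl bromide by intramolecular Negishi coupling with Pd(P(t-Bu)3)2 at 2 mM to give 25.

Step 13 (intermolecular coupling of the hindered C13 borane, iodide-over-bromide selectivity, facial selectivity at C14). The fallback sets out from 18 and 12, replaces steps 11–14, and comes back at 25; it makes the unhindered C3–C4 bond first and closes the ring at C12–C13. LiC≡CSiMe3 with LaCl3·2LiCl adds to 18 to give the silylated alkynyl carbinol F6. 9-BBN-H hydroborates its vinyl group to the alkylborane F7, which is coupled with the vinyl bromide 12 (Pd(dppf)Cl2, Cs2CO3, 60 °C) to the silylated coupling product F8. K2CO3/MeOH in the work-up gives the terminal alkyne F9. Methylalumination (Me3Al, Cp2ZrCl2) gives the alkenylalane F10, and iodine converts it into the (E)-vinyl iodide F11. 9-BBN-H then adds to the exocyclic methylene to give the alkylborane F12, and intramolecular Suzuki coupling at high dilution closes the ring to 25.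

**Further compounds**

F1 | step 15 | (2E)-5-12-5 tricyclic enone, C12 ketone conjugated to tetrasubstituted C10=C11 (C12 syn to C6) | C/C1=C2\CC[C@@H](C)[C@@H]2CC/C(C)=C/C[C@@]3(C)CC[C@H](C(C)C)[C@@H]3CC1=O
F2 | step 15 | 3-methylidene tetracyclic alcohol (target skeleton with C3=CH2, 12α-OH, 2β-H) | C/C1=C2\CC[C@@H](C)[C@@H]2CCC(=C)[C@H]2C[C@@]3(C)CC[C@H](C(C)C)[C@@H]3C[C@]12O
F3 | step 14 | primary alcohol from hydroboration–oxidation of 23 (diol, OH on C4) | OCC[C@H]1[C@H](C)CC[C@]1(O)/C(C)=C/C[C@H]2[C@@H](C(C)C)CC[C@]2(C)C/C=C(\C)Br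
F4 | step 14 | primary iodide (I on C4) | ICC[C@H]1[C@H](C)CC[C@]1(O)/C(C)=C/C[C@H]2[C@@H](C(C)C)CC[C@]2(C)C/C=C(\C)Br
F5 | step 14 | alkylzinc iodide (Zn on C4) | I[Zn]CC[C@H]1[C@H](C)CC[C@]1(O)/C(C)=C/C[C@H]2[C@@H](C(C)C)CC[C@]2(C)C/C=C(\C)Br
F6 | step 13 | (1R,2S,3R)-2-ethenyl-3-methyl-1-[(trimethylsilyl)ethynyl]cyclopentan-1-ol | C=C[C@H]1[C@H](C)CC[C@]1(O)C#C[Si](C)(C)C
F7 | step 13 | B-alkyl-9-BBN of F6 (boron on C4) | B1(CC[C@H]2[C@H](C)CC[C@]2(O)C#C[Si](C)(C)C)C3CCCC1CCC3
F8 | step 13 | silylated coupling product (C3–C4 bond made, exocyclic methylene intact) | C=C1[C@@H](C(C)C)CC[C@]1(C)C/C=C(\C)CC[C@H]2[C@H](C)CC[C@]2(O)C#C[Si](C)(C)C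
F9 | step 13 | terminal alkyne after desilylation | C=C1[C@@H](C(C)C)CC[C@]1(C)C/C=C(\C)CC[C@H]2[C@H](C)CC[C@]2(O)C#C
F10 | step 13 | (E)-alkenyl(dimethyl)alane dimethylaluminium alkoxide of F9 | C=C1[C@@H](C(C)C)CC[C@]1(C)C/C=C(\C)CC[C@H]2[C@H](C)CC[C@]2(O[Al](C)C)/C(C)=C/[Al](C)C
F11 | step 13 | (E)-vinyl iodide (I on C12) with exocyclic methylene | C=C1[C@@H](C(C)C)CC[C@]1(C)C/C=C(\C)CC[C@H]2[C@H](C)CC[C@]2(O)/C(C)=C/I
F12 | step 13 | B-alkyl-9-BBN of F11 (boron on C13) | B1(C[C@H]2[C@@H](C(C)C)CC[C@]2(C)C/C=C(\C)CC[C@H]3[C@H](C)CC[C@]3(O)/C(C)=C/I)C4CCCC1CCC4
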